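Constants first: none is given, so read one from the runs. Write the rate as k(t)·S·R, with S substrate, R partner, and a, b their charges. Count partner one for one with substrate, so R = b − a + S. Then define the allowance Θ(t), the integral of k over the clock up to t, which any reading gives:

Θ = ln[R·a/(S·b)] / (b − a)

| setting | birch | maple | alder | elm | larch |
|---|---|---|---|---|---|
| substrate | 250 mM | 130 mM | 250 mM | 500 mM | 250 mM |
| partner | 275 mM | 155 mM | 140 mM | 275 mM | 140 mM |
| free catalyst | 0.500 mM | 0.500 mM | 0.500 mM | 0.500 mM | 1.50 mM |
| time |  |  |  |  | 51 min |

- birch run (time / min: [substrate] / mM): 1.8: 190.5; 5.5: 150.7; 11: 128.2; 17: 118.7; 24: 113.7; 32: 108.4; 41: 106.7; 51: 102.6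
- maple run (time / min: [substrate] / mM): 1.8: 111.9; 5.5: 95.4; 11: 84.3; 17: 80.5; 24: 77.5; 32: 73.5; 41: 73.5; 51: 72.0
- alder run (time / min: [substrate] / mM): 1.8: 219.1; 5.5: 192.2; 11: 180.9; 17: 174.0; 24: 170.8; 32: 167.0; 41: 164.4; 51: 166.7
- elm run (time / min: [substrate] / mM): 1.8: 396.0; 5.5: 332.9; 11: 306.5; 17: 295.7; 24: 289.4; 32: 284.9; 41: 282.6; 51: 281.3

(standard deviation of a reading: 1 mM)

- how the opening rate goes with [substrate] round the charge of the birch run: the exponent of the rate at two percent of substrate gone to target (one fixed amount of target, the same in the runs compared)
- how the opening rate goes with [partner] round the charge of the birch run: the exponent of the rate at two percent of substrate gone to target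
- the maple run starts with 120 mM less of substrate and of partner than the birch run, and with no target. Compared where both hold the same amount of substrate, once fifteen percent of what the maple run was charged with has turned into target, is the maple run faster, slower or alike (within a tenth)?
- substrate in the larch run at 51 min, as a share of the substrate charged

- Overall: substrate + partner -> target, with free catalyst as catalyst.
- Constant volume, constant temperature.
- An order is taken over about fifteen percent of the charge, up and down.

At 1.8 min, birch gives 1.12 /M, maple 1.03 /M, alder 1.07 /M and elm 1.08 /M. Very different charges read alike, so take orders of 1 in substrate and in partner.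

Now turn the maple question round. For "alike", k in the birch run at the shared substrate would have to match k in the maple run there. The asked point falls just after 1.8 min in the maple run, with substrate near 111.9 mM. The birch run passes that amount between 24 min and 32 min. Both runs then hold the same partner by the count, so the rate ratio is the ratio of the slopes of Θ. Maple's average opening slope is 0.572 /M/min. Birch's slope there is 0.0439 /M/min. The ratio reads 13.0, far from alike, so maple is faster.

For the larch run, take the alder reading at 51 min, the same reagent charges with a third of the catalyst: 4.53 /M, the allowance spent by that clock. Partner is the limiting reagent of this charge. An unchanged allowance keeps 66.7 % of the substrate. An allowance scaled with the catalyst keeps 50.3 %. Take the geometric middle of the two allowances, which is my own commitment: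

Θ = 7.85 /M, so substrate share = 57.6 %

The forecast gives orders 1 and 1, maple faster, and larch 52 %, lower than my figure, on the ground that “The catalyst is dying with clock time”.

The simulation gives orders 1.0 and 1.0, maple faster by a ratio of 14, and larch 59.1 %.

    2 free catalyst ⇌ catalyst dimer, settled at all times (722.0 /M)
    free catalyst + substrate + partner → target + free catalyst (2244 /M²/min)
    2 free catalyst → 2 spent catalyst (750.0 /M/min)
    partner → lost reagent (0.01752 /min)

Turned back into the allowance, the larch result reads 7.14 /M, which is 1.58 times the alder allowance for 3.00 times the catalyst. The shortfall comes from free catalyst turning into spent catalyst: without that step the larch run keeps 47.2 %, an allowance of 19.2 /M. The same step opens the gap in slopes between maple and birch: without it their rate ratio falls from 14 to 1.1.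

The numbers in the tables are calculated from invented constants, and the scatter is random.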